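**Retrosynthetic overview**

- The strategy rests on ring A of the chromene. Its two oxygens are meta to each other on C7 and C8a with an unsubstituted C8 between them. C6, next to C7, bears the only stereocentre as a 1-oxyethyl group, which is the O–CH(CH3)–C unit of (S)-lactic acid.
- Last disconnection: the (Z)-enol ether O–C(sp2) bond. It is made by CuI-catalysed O-vinylation of the ring A carbinol with a (Z)-vinyl iodide that carries ring C. The iodide comes from 2-bromo-5-methylphenol and propargyl alcohol by anti-carbomagnesiation–iodination.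
- Ring B (the pyran) is opened at O1–C2 and C4–C4a to a 1,1-dimethylpropargyl aryl ether on the C8a oxygen (propargyl Claisen rearrangement, then oxa-6π closure).
- Ring A is opened at C7–C8, C8a–C4a and C6–C7 to (triisopropylsilyloxy)ethyne and the vinylketene released from a lactate-derived diazo enone.
- Ring order: ring A first, ring B second; ring C is bought as the bromocresol.

Key step: step 9

Assumption: (triisopropylsilyloxy)ethyne is not treated as purchasable and is made in steps 6 to 8. From step 9 onwards no acidic reagent is used, because the C6 carbinol carbon is ortho and para to ring oxygens and would ionise.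

**Route**

Step 1
Reactants: 1 ethyl (S)-lactate
Product: 2 ethyl (2S)-2-(tert-butyldimethylsilyloxy)propanoate
Conditions: t-BuMe2SiCl, imidazole, DMF, 0 → 25 °C
Reagents that add atoms: tert-butyldimethylsilyl chloride, CC(C)(C)[Si](C)(C)Cl
Why: Standard O-silylation of a secondary alcohol (silyl ether formation) that does not touch the stereocentre.

Step 2
Reactants: 2 ethyl (2S)-2-(tert-butyldimethylsilyloxy)propanoate
Product: 4 (2S)-2-(tert-butyldimethylsilyloxy)propanal, via aluminium hemiacetal 3 (not isolated)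
Conditions: i-Bu2AlH (1.1 equiv), CH2Cl2, −78 °C; MeOH, then aq. KNaC4H4O6; used crude at once
Reagents that add atoms: none
Why: Partial ester reduction with i-Bu2AlH stops at the tetrahedral aluminium hemiacetal 3 at −78 °C and releases the aldehyde only on work-up, and cold neutral handling keeps the α-stereocentre.

Step 3
Reactants: 4 (2S)-2-(tert-butyldimethylsilyloxy)propanal; 5 1-(triphenylphosphoranylidene)propan-2-one
Product: 6 (3E,5S)-5-(tert-butyldimethylsilyloxy)hex-3-en-2-one
Conditions: CH2Cl2, 25 → 40 °C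
Reagents that add atoms: none
Why: Wittig olefination with a stabilised ylide should give the (E)-enone under base-free conditions that do not epimerise the α-silyloxy aldehyde.

Step 4
Reactants: 6 (3E,5S)-5-(tert-butyldimethylsilyloxy)hex-3-en-2-one
Product: 8 (5E,7S)-7-(tert-butyldimethylsilyloxy)-1,1,1-trifluorooct-5-ene-2,4-dione, via lithium dienolate 7 (not isolated)
Conditions: LiN(SiMe3)2 (1.1 equiv), THF, −78 °C; CF3CO2CH2CF3 (1.2 equiv), −78 °C; cold dilute aq. HCl/Et2O work-up; used crude
Reagents that add atoms: 2,2,2-trifluoroethyl trifluoroacetate, O=C(OCC(F)(F)F)C(F)(F)F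
Why: Kinetic deprotonation of the methyl ketone gives the cross-conjugated enolate 7 (not the γ-dienolate, so the stereocentre stays untouched), which undergoes Claisen-type C-trifluoroacetylation.

Step 5
Reactants: 8 (5E,7S)-7-(tert-butyldimethylsilyloxy)-1,1,1-trifluorooct-5-ene-2,4-dione
Product: 9 (3E,5S)-5-(tert-butyldimethylsilyloxy)-1-diazohex-3-en-2-one
Conditions: MeSO2N3 (1.5 equiv), Et3N (1.5 equiv), H2O (1 equiv), MeCN, 25 °C
Reagents that add atoms: methanesulfonyl azide, CS(=O)(=O)N=[N+]=[N-]
Why: Detrifluoroacetylative diazo transfer (a Regitz-type transfer in which the activating trifluoroacetyl group leaves as the N-acylsulfonamide) should give the α′-diazo enone with no base strong enough to affect the γ-stereocentre.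

Step 6
Reactants: 10 tetrahydrofuran
Product: 12 triisopropyl(vinyloxy)silane, via lithium ethenolate 11 (not isolated)
Conditions: n-BuLi (hexanes), THF, 25 °C, 16 h; i-Pr3SiOTf, −78 → 0 °C
Reagents that add atoms: triisopropylsilyl trifluoromethanesulfonate, CC(C)[Si](OS(=O)(=O)C(F)(F)F)(C(C)C)C(C)C
Why: Cycloreversion of 2-lithiated tetrahydrofuran gives ethylene and the lithium enolate of acetaldehyde 11, and O-silylation of this enolate with the bulky silyl triflate gives the enol ether.

Step 7
Reactants: 12 triisopropyl(vinyloxy)silane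
Product: 14 [(Z)-2-bromovinyloxy]triisopropylsilane, via 1,2-dibromoethyl silyl ether 13 (not isolated)
Conditions: Br2 (1.0 equiv), CH2Cl2, −78 °C; Et3N (1.5 equiv), −78 → 25 °C; distillation
Reagents that add atoms: bromine, BrBr
Why: Bromination–dehydrobromination of an enol ether should give the 2-bromovinyl ether, mainly as the Z isomer (cis effect of 1-halo-2-oxyalkenes), with the bulky i-Pr3Si group slowing desilylation of the oxocarbenium intermediate.

Step 8
Reactants: 14 [(Z)-2-bromovinyloxy]triisopropylsilane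
Product: 16 (triisopropylsilyloxy)ethyne, via lithium siloxyacetylide 15 (not isolated)
Conditions: LiN(i-Pr)2 (2.2 equiv), THF, −78 °C; AcOH in THF, −78 °C; pentane, pH 7 wash, distillation
Reagents that add atoms: none
Why: Anti E2 dehydrobromination of the (Z)-2-bromovinyl ether, as in the classical preparation of alkoxyacetylenes, should give the ynol ether, which the second equivalent of amide holds as acetylide 15 until cold protonation.

Step 9
Reactants: 9 (3E,5S)-5-(tert-butyldimethylsilyloxy)-1-diazohex-3-en-2-one; 16 (triisopropylsilyloxy)ethyne (2 equiv)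
Product: 21 2-[(1S)-1-(tert-butyldimethylsilyloxy)ethyl]-5-(triisopropylsilyloxy)phenol, via vinylketene 17 (not isolated), via 4-vinylcyclobutenone 18 (not isolated), via dienylketene 19 (not isolated), via cyclohexa-2,4-dienone 20 (not isolated)
Conditions: ClCH2CH2Cl (0.2 M, degassed), hν 254 nm (low-pressure Hg lamps, quartz), 25 °C; then 80 °C in the dark
Reagents that add atoms: none
Why: Light expels N2 from 9 and the alkenyl group migrates (photochemical Wolff rearrangement) to give vinylketene 17, which the ynol ether 16 traps in a [2+2] cycloaddition: the ketene carbonyl carbon (future C7) bonds to the nucleophilic CH terminus of 16 (C8) and the ketene α-carbon (C4a) to the siloxy carbon (C8a), giving cyclobutenone 18. Warming opens 18 by reversible 4π electrocyclic ring opening to dienylketene 19, and ring A closes by thermal disrotatory 6π electrocyclisation that forms C6–C7, after which dienone 20 tautomerises to phenol 21. The closest known reaction type is the Danheiser benzannulation of photochemically generated vinylketenes with alkoxy- and siloxyalkynes; the unsubstituted siloxyalkyne is the less common partner but reacts through the same polarised terminus. No stereocentre is formed (C4 of 18 and C6 of 20 are transient and vanish on aromatisation), and the lactate-derived carbinol carbon stays sp3 and is never ionised or deprotonated, so its S configuration is carried through. The step needs regioselectivity in the [2+2] event, which the oxygen-polarised triple bond of 16 secures, so that the two oxygens end up meta with C8–H between them and the side chain ortho to the free phenol. It also needs the dienylketene rotamer that can cyclise, which is supplied because ring opening is reversible and 6π closure is not, and it delivers the two oxygens already differentiated (free OH on C7, silyl ether on C8a).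

Step 10
Reactants: 21 2-[(1S)-1-(tert-butyldimethylsilyloxy)ethyl]-5-(triisopropylsilyloxy)phenol
Product: 22 tert-butyl{(1S)-1-[2-methoxy-4-(triisopropylsilyloxy)phenyl]ethoxy}dimethylsilane
Conditions: MeI (3 equiv), K2CO3 (2 equiv), acetone, 25 °C
Reagents that add atoms: iodomethane, CI
Why: Williamson O-methylation of the only free phenol under mild anhydrous carbonate conditions should leave both silyl ethers in place.

Step 11
Reactants: 22 tert-butyl{(1S)-1-[2-methoxy-4-(triisopropylsilyloxy)phenyl]ethoxy}dimethylsilane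
Product: 23 4-[(1S)-1-(tert-butyldimethylsilyloxy)ethyl]-3-methoxyphenol
Conditions: Bu4NF (1.05 equiv), THF, −20 → 0 °C; pH 7 buffer (NaH2PO4/Na2HPO4)
Reagents that add atoms: none
Why: Fluoride desilylation is much faster for the aryl silyl ether (phenoxide leaving group) than for the hindered secondary alkyl silyl ether, so one equivalent of fluoride at low temperature should free only the C8a oxygen.

Step 12
Reactants: 23 4-[(1S)-1-(tert-butyldimethylsilyloxy)ethyl]-3-methoxyphenol; 24 3-chloro-3-methylbut-1-yne (2 equiv)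
Product: 25 tert-butyl{(1S)-1-[2-methoxy-4-(2-methylbut-3-yn-2-yloxy)phenyl]ethoxy}dimethylsilane
Conditions: DBU (2.2 equiv), CuCl2·2H2O (1 mol%), MeCN, 0 °C
Reagents that add atoms: none
Why: Copper-catalysed propargylic substitution (O-alkylation of the phenoxide by the tertiary propargylic chloride through a copper acetylide) should give the aryl 1,1-dimethylpropargyl ether at 0 °C without acid.

Step 13
Reactants: 25 tert-butyl{(1S)-1-[2-methoxy-4-(2-methylbut-3-yn-2-yloxy)phenyl]ethoxy}dimethylsilane
Product: 28 tert-butyl[(1S)-1-(7-methoxy-2,2-dimethyl-2H-chromen-6-yl)ethoxy]dimethylsilane, via ortho-allenylphenol 26 (not isolated), via ortho-quinone methide 27 (not isolated)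
Conditions: o-xylene (0.05 M, degassed), 140 °C
Reagents that add atoms: none
Why: Aromatic propargyl Claisen rearrangement to allenylphenol 26, 1,5-hydrogen shift to quinone methide 27 and oxa-6π electrocyclisation close ring B, and attack at C4a (para to the methoxy group) should be preferred over the hindered C8 between the two oxygens.

Step 14
Reactants: 28 tert-butyl[(1S)-1-(7-methoxy-2,2-dimethyl-2H-chromen-6-yl)ethoxy]dimethylsilane
Product: 29 (1S)-1-(7-methoxy-2,2-dimethyl-2H-chromen-6-yl)ethan-1-ol
Conditions: Bu4NF (1.5 equiv), THF, 0 → 25 °C; pH 7 buffer (NaH2PO4/Na2HPO4); chromatography on Et3N-deactivated silica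
Reagents that add atoms: none
Why: Fluoride desilylation of the secondary silyl ether attacks silicon only, so the electron-rich benzylic C–O bond is not broken and the configuration is kept.

Step 15
Reactants: 30 2-bromo-5-methylphenol
Product: 31 (2-bromo-5-methylphenoxy)triisopropylsilane
Conditions: i-Pr3SiCl (1.2 equiv), imidazole (2.5 equiv), DMF, 25 °C
Reagents that add atoms: triisopropylsilyl chloride, CC(C)[Si](Cl)(C(C)C)C(C)C
Why: O-silylation of the phenol with a bulky silyl group, chosen to resist 1,3-silyl migration to carbon in the Grignard reagent and the carbonate base of step 18.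

Step 16
Reactants: 31 (2-bromo-5-methylphenoxy)triisopropylsilane (2.5 equiv); 32 propargyl alcohol
Product: 35 (2Z)-3-iodo-2-[4-methyl-2-(triisopropylsilyloxy)phenyl]prop-2-en-1-ol, via arylmagnesium bromide 33 (not isolated), via magnesium chelate 34 (not isolated)
Conditions: Mg, THF, 25–45 °C; 32, CuI (10 mol%), THF, 0 → 25 °C; I2, −40 → 0 °C; aq. Na2S2O3/NH4Cl
Reagents that add atoms: iodine, II
Why: Copper-catalysed anti-carbomagnesiation of the magnesium alkoxide of propargyl alcohol places the aryl group on C2 and magnesium on C3 in the five-membered chelate 34, so iodinolysis with retention should give the (Z)-iodide with iodine cis to CH2OH.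

Step 17
Reactants: 35 (2Z)-3-iodo-2-[4-methyl-2-(triisopropylsilyloxy)phenyl]prop-2-en-1-ol
Product: 36 tert-butyl({(2Z)-3-iodo-2-[4-methyl-2-(triisopropylsilyloxy)phenyl]prop-2-en-1-yl}oxy)dimethylsilane
Conditions: t-BuMe2SiCl (1.2 equiv), imidazole (2 equiv), CH2Cl2, 0 → 25 °C
Reagents that add atoms: tert-butyldimethylsilyl chloride, CC(C)(C)[Si](C)(C)Cl
Why: O-silylation of the primary allylic alcohol removes the competing nucleophile before the C–O coupling.

Step 18
Reactants: 29 (1S)-1-(7-methoxy-2,2-dimethyl-2H-chromen-6-yl)ethan-1-ol; 36 tert-butyl({(2Z)-3-iodo-2-[4-methyl-2-(triisopropylsilyloxy)phenyl]prop-2-en-1-yl}oxy)dimethylsilane (1.5 equiv)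
Product: 37 tert-butyl{[(2Z)-3-[(1S)-1-(7-methoxy-2,2-dimethyl-2H-chromen-6-yl)ethoxy]-2-[4-methyl-2-(triisopropylsilyloxy)phenyl]prop-2-en-1-yl]oxy}dimethylsilane
Conditions: CuI (20 mol%), 3,4,7,8-tetramethyl-1,10-phenanthroline (40 mol%), Cs2CO3 (2 equiv), toluene, 80 °C, argon
Reagents that add atoms: none
Why: Copper-catalysed Ullmann-type C–O coupling of an alcohol with a vinyl iodide forms the O–C(sp2) bond with retention of alkene geometry, so neither the carbinol stereocentre nor the (Z)-geometry should be disturbed.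

Step 19
Reactants: 37 tert-butyl{[(2Z)-3-[(1S)-1-(7-methoxy-2,2-dimethyl-2H-chromen-6-yl)ethoxy]-2-[4-methyl-2-(triisopropylsilyloxy)phenyl]prop-2-en-1-yl]oxy}dimethylsilane
Product: 38 2-{(1Z)-3-hydroxy-1-[(1S)-1-(7-methoxy-2,2-dimethyl-2H-chromen-6-yl)ethoxy]prop-1-en-2-yl}-5-methylphenol (CNP0279099.1)
Conditions: Bu4NF (3 equiv), THF, 0 → 25 °C; pH 7 buffer (NaH2PO4/Na2HPO4)
Reagents that add atoms: none
Why: Global fluoride desilylation should cleave the aryl and the primary silyl ether in one operation under conditions that leave the acid-labile enol ether and benzylic ether intact.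

**Compound list**

1 | ethyl (S)-lactate | CCOC(=O)[C@H](C)O | starting material
2 | ethyl (2S)-2-(tert-butyldimethylsilyloxy)propanoate | CCOC(=O)[C@H](C)O[Si](C)(C)C(C)(C)C | intermediate
3 | [(2S)-2-(tert-butyldimethylsilyloxy)-1-ethoxypropoxy]diisobutylalane (aluminium hemiacetal, not isolated) | CCOC(O[Al](CC(C)C)CC(C)C)[C@H](C)O[Si](C)(C)C(C)(C)C | intermediate
4 | (2S)-2-(tert-butyldimethylsilyloxy)propanal | C[C@H](O[Si](C)(C)C(C)(C)C)C=O | intermediate
5 | 1-(triphenylphosphoranylidene)propan-2-one | CC(=O)C=P(c1ccccc1)(c1ccccc1)c1ccccc1 | starting material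
6 | (3E,5S)-5-(tert-butyldimethylsilyloxy)hex-3-en-2-one | CC(=O)/C=C/[C@H](C)O[Si](C)(C)C(C)(C)C | intermediate
7 | lithium (3E,5S)-5-(tert-butyldimethylsilyloxy)hexa-1,3-dien-2-olate (not isolated) | [Li+].[O-]C(=C)/C=C/[C@H](C)O[Si](C)(C)C(C)(C)C | intermediate
8 | (5E,7S)-7-(tert-butyldimethylsilyloxy)-1,1,1-trifluorooct-5-ene-2,4-dione | O=C(CC(=O)C(F)(F)F)/C=C/[C@H](C)O[Si](C)(C)C(C)(C)C | intermediate
9 | (3E,5S)-5-(tert-butyldimethylsilyloxy)-1-diazohex-3-en-2-one | O=C(C=[N+]=[N-])/C=C/[C@H](C)O[Si](C)(C)C(C)(C)C | intermediate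
10 | tetrahydrofuran | C1CCOC1 | starting material
11 | lithium ethenolate (not isolated) | [Li+].[O-]C=C | intermediate
12 | triisopropyl(vinyloxy)silane | C=CO[Si](C(C)C)(C(C)C)C(C)C | intermediate
13 | (1,2-dibromoethoxy)triisopropylsilane (racemic, not isolated) | BrCC(Br)O[Si](C(C)C)(C(C)C)C(C)C | intermediate
14 | [(Z)-2-bromovinyloxy]triisopropylsilane | Br/C=C\O[Si](C(C)C)(C(C)C)C(C)C | intermediate
15 | lithium (triisopropylsilyloxy)acetylide (not isolated) | [Li]C#CO[Si](C(C)C)(C(C)C)C(C)C | intermediate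
16 | (triisopropylsilyloxy)ethyne | C#CO[Si](C(C)C)(C(C)C)C(C)C | intermediate
17 | (3E,5S)-5-(tert-butyldimethylsilyloxy)hexa-1,3-dien-1-one (vinylketene, not isolated) | O=C=C/C=C/[C@H](C)O[Si](C)(C)C(C)(C)C | intermediate
18 | 4-[(1E,3S)-3-(tert-butyldimethylsilyloxy)but-1-en-1-yl]-3-(triisopropylsilyloxy)cyclobut-2-en-1-one (C4 epimers, not isolated) | O=C1C=C(O[Si](C(C)C)(C(C)C)C(C)C)C1/C=C/[C@H](C)O[Si](C)(C)C(C)(C)C | intermediate
19 | (3E,5E,7S)-7-(tert-butyldimethylsilyloxy)-3-(triisopropylsilyloxy)octa-1,3,5-trien-1-one (dienylketene, not isolated) | O=C=C/C(O[Si](C(C)C)(C(C)C)C(C)C)=C\C=C\[C@H](C)O[Si](C)(C)C(C)(C)C | intermediate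
20 | 6-[(1S)-1-(tert-butyldimethylsilyloxy)ethyl]-3-(triisopropylsilyloxy)cyclohexa-2,4-dien-1-one (C6 epimers, not isolated) | O=C1C=C(O[Si](C(C)C)(C(C)C)C(C)C)C=CC1[C@H](C)O[Si](C)(C)C(C)(C)C | intermediate
21 | 2-[(1S)-1-(tert-butyldimethylsilyloxy)ethyl]-5-(triisopropylsilyloxy)phenol | C[C@H](O[Si](C)(C)C(C)(C)C)c1ccc(O[Si](C(C)C)(C(C)C)C(C)C)cc1O | intermediate
22 | tert-butyl{(1S)-1-[2-methoxy-4-(triisopropylsilyloxy)phenyl]ethoxy}dimethylsilane | C[C@H](O[Si](C)(C)C(C)(C)C)c1ccc(O[Si](C(C)C)(C(C)C)C(C)C)cc1OC | intermediate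
23 | 4-[(1S)-1-(tert-butyldimethylsilyloxy)ethyl]-3-methoxyphenol | C[C@H](O[Si](C)(C)C(C)(C)C)c1ccc(O)cc1OC | intermediate
24 | 3-chloro-3-methylbut-1-yne | CC(C)(Cl)C#C | starting material
25 | tert-butyl{(1S)-1-[2-methoxy-4-(2-methylbut-3-yn-2-yloxy)phenyl]ethoxy}dimethylsilane | C[C@H](O[Si](C)(C)C(C)(C)C)c1ccc(OC(C)(C)C#C)cc1OC | intermediate
26 | 4-[(1S)-1-(tert-butyldimethylsilyloxy)ethyl]-5-methoxy-2-(3-methylbuta-1,2-dien-1-yl)phenol (not isolated) | C[C@H](O[Si](C)(C)C(C)(C)C)c1cc(C=C=C(C)C)c(O)cc1OC | intermediate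
27 | (6Z)-4-[(1S)-1-(tert-butyldimethylsilyloxy)ethyl]-3-methoxy-6-(3-methylbut-2-en-1-ylidene)cyclohexa-2,4-dien-1-one (not isolated) | O=C1C=C(OC)C([C@H](C)O[Si](C)(C)C(C)(C)C)=C/C1=C/C=C(C)C | intermediate
28 | tert-butyl[(1S)-1-(7-methoxy-2,2-dimethyl-2H-chromen-6-yl)ethoxy]dimethylsilane | COc1cc2c(cc1[C@H](C)O[Si](C)(C)C(C)(C)C)C=CC(C)(C)O2 | intermediate
29 | (1S)-1-(7-methoxy-2,2-dimethyl-2H-chromen-6-yl)ethan-1-ol | COc1cc2c(cc1[C@H](C)O)C=CC(C)(C)O2 | intermediate
30 | 2-bromo-5-methylphenol | Cc1ccc(Br)c(O)c1 | starting material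
31 | (2-bromo-5-methylphenoxy)triisopropylsilane | Cc1ccc(Br)c(O[Si](C(C)C)(C(C)C)C(C)C)c1 | intermediate
32 | propargyl alcohol (prop-2-yn-1-ol) | C#CCO | starting material
33 | [4-methyl-2-(triisopropylsilyloxy)phenyl]magnesium bromide (not isolated) | Cc1ccc([Mg]Br)c(O[Si](C(C)C)(C(C)C)C(C)C)c1 | intermediate
34 | 4-[4-methyl-2-(triisopropylsilyloxy)phenyl]-2,5-dihydro-1,2-oxamagnesole (cyclic alkenylmagnesium alkoxide, not isolated) | Cc1ccc(C2=C[Mg]OC2)c(O[Si](C(C)C)(C(C)C)C(C)C)c1 | intermediate
35 | (2Z)-3-iodo-2-[4-methyl-2-(triisopropylsilyloxy)phenyl]prop-2-en-1-ol | I/C=C(\CO)c1ccc(C)cc1O[Si](C(C)C)(C(C)C)C(C)C | intermediate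
36 | tert-butyl({(2Z)-3-iodo-2-[4-methyl-2-(triisopropylsilyloxy)phenyl]prop-2-en-1-yl}oxy)dimethylsilane | I/C=C(\CO[Si](C)(C)C(C)(C)C)c1ccc(C)cc1O[Si](C(C)C)(C(C)C)C(C)C | intermediate
37 | tert-butyl{[(2Z)-3-[(1S)-1-(7-methoxy-2,2-dimethyl-2H-chromen-6-yl)ethoxy]-2-[4-methyl-2-(triisopropylsilyloxy)phenyl]prop-2-en-1-yl]oxy}dimethylsilane | COc1cc2c(cc1[C@H](C)O/C=C(\CO[Si](C)(C)C(C)(C)C)c1ccc(C)cc1O[Si](C(C)C)(C(C)C)C(C)C)C=CC(C)(C)O2 | intermediate
38 | 2-{(1Z)-3-hydroxy-1-[(1S)-1-(7-methoxy-2,2-dimethyl-2H-chromen-6-yl)ethoxy]prop-1-en-2-yl}-5-methylphenol | COc1cc2c(cc1[C@H](C)O/C=C(\CO)c1ccc(C)cc1O)C=CC(C)(C)O2 | target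

**Step count**

Total: 19 steps. Longest linear sequence: 13 steps (steps 1–5, 9–14, 18, 19) from ethyl (S)-lactate.

**Steps most likely to fail**

Step 18 (O-vinylation). The hindered secondary alkoxide may transfer slowly to copper and the trisubstituted iodide may react slowly. Silyl transfer from the aryl silyl ether of 36 to the caesium alkoxide, or reduction of the C–I bond, could then overtake C–O bond formation. The fallback sets out from 29 and returns at 37, and it builds the enol ether on the oxygen of 29 instead of coupling to it. Deprotonation of 29 with KH and addition to trichloroethylene should give 6-{(1S)-1-[(E)-1,2-dichlorovinyloxy]ethyl}-7-methoxy-2,2-dimethyl-2H-chromene F1. Treatment with n-BuLi (2.2 equiv, −78 °C) converts it into the lithium alkynyl ether F2. Paraformaldehyde traps this as 3-[(1S)-1-(7-methoxy-2,2-dimethyl-2H-chromen-6-yl)ethoxy]prop-2-yn-1-ol F3, and t-BuMe2SiCl with imidazole gives its tert-butyldimethylsilyl ether F4. Syn hydroboration with dicyclohexylborane at 0 °C places boron on the carbon remote from oxygen and gives the (Z)-alkenyl(dicyclohexyl)borane F5. This is coupled in the same flask with aryl bromide 31 (Pd(PPh3)4, aq. K3PO4, THF, 50 °C; Suzuki–Miyaura coupling with retention) to give 37. F3 and F4 are kept below 25 °C, because secondary benzylic ynol ethers rearrange on heating.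

Step 9 (benzannulation). The photochemical stage may be inefficient: secondary photolysis of 18 or 21 at 254 nm, 1,3-silyl shift of 16 to the silylketene, or acylation of phenol 21 by ketene 17. The fallback sets out from 9 and returns at 21, and it generates the same vinylketene in the dark. Silver benzoate-catalysed Wolff rearrangement of 9 in THF–H2O with Et3N should give (3E,5S)-5-(tert-butyldimethylsilyloxy)hex-3-enoic acid F6. The neutral reagent 1-chloro-N,N,2-trimethylprop-1-en-1-amine converts it into (3E,5S)-5-(tert-butyldimethylsilyloxy)hex-3-enoyl chloride F7. Slow addition of F7 to Et3N and 16 in toluene at 25 °C forms 17 by dehydrochlorination; 16 captures it as 18, and heating to 80 °C takes 18 through 19 and 20 to 21.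

Step 16 (carbomagnesiation). The bulky ortho silyloxy group may slow addition of the arylcopper species to the alkynyl alkoxide, so that deprotonation of the alkyne C–H or silyl migration from oxygen to the carbanionic carbon competes. The fallback sets out from 30 and returns at 35, and it uses a small chelating protecting group for the organometallic stage. Chloromethyl methyl ether and i-Pr2NEt convert 30 into 1-bromo-2-(methoxymethoxy)-4-methylbenzene F8. Its Grignard reagent, [2-(methoxymethoxy)-4-methylphenyl]magnesium bromide F9, adds to 32 under CuI catalysis to give the magnesium chelate 4-[2-(methoxymethoxy)-4-methylphenyl]-2,5-dihydro-1,2-oxamagnesole F10. Iodine then gives (2Z)-3-iodo-2-[2-(methoxymethoxy)-4-methylphenyl]prop-2-en-1-ol F11. HCl in MeOH, harmless at this stage, removes the acetal to give 2-[(1Z)-3-hydroxy-1-iodoprop-1-en-2-yl]-5-methylphenol F12. NaH (1.0 equiv) followed by i-Pr3SiCl silylates the phenoxide selectively and returns 35.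

**Further compounds**

F1 | step 18 | 6-{(1S)-1-[(E)-1,2-dichlorovinyloxy]ethyl}-7-methoxy-2,2-dimethyl-2H-chromene | COc1cc2c(cc1[C@H](C)O/C(Cl)=C\Cl)C=CC(C)(C)O2
F2 | step 18 | lithium 2-[(1S)-1-(7-methoxy-2,2-dimethyl-2H-chromen-6-yl)ethoxy]acetylide | COc1cc2c(cc1[C@H](C)OC#C[Li])C=CC(C)(C)O2
F3 | step 18 | 3-[(1S)-1-(7-methoxy-2,2-dimethyl-2H-chromen-6-yl)ethoxy]prop-2-yn-1-ol | COc1cc2c(cc1[C@H](C)OC#CCO)C=CC(C)(C)O2
F4 | step 18 | tert-butyl({3-[(1S)-1-(7-methoxy-2,2-dimethyl-2H-chromen-6-yl)ethoxy]prop-2-yn-1-yl}oxy)dimethylsilane | COc1cc2c(cc1[C@H](C)OC#CCO[Si](C)(C)C(C)(C)C)C=CC(C)(C)O2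
F5 | step 18 | {(1Z)-3-(tert-butyldimethylsilyloxy)-1-[(1S)-1-(7-methoxy-2,2-dimethyl-2H-chromen-6-yl)ethoxy]prop-1-en-2-yl}dicyclohexylborane | COc1cc2c(cc1[C@H](C)O/C=C(\CO[Si](C)(C)C(C)(C)C)B(C1CCCCC1)C1CCCCC1)C=CC(C)(C)O2
F6 | step 9 | (3E,5S)-5-(tert-butyldimethylsilyloxy)hex-3-enoic acid | OC(=O)C/C=C/[C@H](C)O[Si](C)(C)C(C)(C)C
F7 | step 9 | (3E,5S)-5-(tert-butyldimethylsilyloxy)hex-3-enoyl chloride | ClC(=O)C/C=C/[C@H](C)O[Si](C)(C)C(C)(C)C
F8 | step 16 | 1-bromo-2-(methoxymethoxy)-4-methylbenzene | Cc1ccc(Br)c(OCOC)c1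
F9 | step 16 | [2-(methoxymethoxy)-4-methylphenyl]magnesium bromide | Cc1ccc([Mg]Br)c(OCOC)c1
F10 | step 16 | 4-[2-(methoxymethoxy)-4-methylphenyl]-2,5-dihydro-1,2-oxamagnesole | Cc1ccc(C2=C[Mg]OC2)c(OCOC)c1
F11 | step 16 | (2Z)-3-iodo-2-[2-(methoxymethoxy)-4-methylphenyl]prop-2-en-1-ol | I/C=C(\CO)c1ccc(C)cc1OCOC
F12 | step 16 | 2-[(1Z)-3-hydroxy-1-iodoprop-1-en-2-yl]-5-methylphenol | I/C=C(\CO)c1ccc(C)cc1O
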